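## Retrosynthetic overview

1. Target ⇐ silyl ether ⇐ syn-1,3-diol: the two acyl C–O bonds are made last, by site-selective O-propanoylation of the allylic C5 hydroxyl and then O-acetylation of C3.
2. Diol ⇐ ethyl enone carrying ring B + α-pyranonyl aldehyde carrying ring A: a boron anti-aldol (Felkin–Anh) with in-flask 1,3-syn reduction forms C3–C4 and sets C3, C4 and C5.
3. Ethyl enone ⇐ oxidation/Wittig of a ring B diol ⇐ a new biocatalytic dynamic kinetic reduction of an α-pyranonyl ethyl ketone (sets C2′ and C3′) ⇐ lateral C-acylation.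
4. Key step, a C–O bond formation: one lipase O-acylation sorts a racemic α-pyranonyl propanol into the (R)-acetate (becomes C2 at ring A) and the (S)-alcohol (becomes C8 at ring B), so both enantiomers are used.
5. Rings: ring A and ring B are the same 4-pyranone, closed once, in step 1, through its ring C–O bond (double acylation and cyclodehydration of pentan-3-one) before any stereocentre exists; no ring is formed later.

Labels: the non-6-ene chain runs from C2 (on ring A, the 6-ethylpyranone) to C8 (on ring B); C3 carries the acetate and C5 the propanoate; C2′ and C3′ are the stereocentres of the 3-hydroxypentan-2-yl group on ring B.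

Assumption: lipase PS acylates the enantiomer of the racemic alcohol that matches in space the fast-reacting (S)-enantiomer of 2-arylpropan-1-ols, which here is the (R)-alcohol.

## Route

Step 1
Reactants: 1 pentan-3-one; 2 propanoic anhydride
Product: 3 2,6-diethyl-3,5-dimethyl-4H-pyran-4-one
Conditions: polyphosphoric acid, 110 °C
Reagents that add atoms: none
Why: Acid-mediated double C-acylation of the ketone to the 3,5,7-trione followed by cyclodehydration (classical polyphosphoric acid pyranone synthesis) closes the ring through its C–O bond, and no stereocentre is involved.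

Step 2
Reactants: 3 2,6-diethyl-3,5-dimethyl-4H-pyran-4-one; 4 formaldehyde (monomer from cracked paraformaldehyde)
Product: 5 rac-2-ethyl-6-(1-hydroxypropan-2-yl)-3,5-dimethyl-4H-pyran-4-one
Conditions: LiN(i-Pr)2 (1.05 equiv), THF, −78 °C; HCHO (g), −78 → −20 °C; aq NH4Cl
Reagents that add atoms: none
Why: Lateral (vinylogous) lithiation of one of the two equivalent ethyl groups gives an extended enolate that adds to formaldehyde (vinylogous aldol-type hydroxymethylation), and the new stereocentre is left racemic on purpose.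

Step 3
Reactants: 5 rac-2-ethyl-6-(1-hydroxypropan-2-yl)-3,5-dimethyl-4H-pyran-4-one
Product: 6 2-ethyl-6-[(2S)-1-hydroxypropan-2-yl]-3,5-dimethyl-4H-pyran-4-one (unreacted enantiomer) and 7 (2R)-2-(6-ethyl-3,5-dimethyl-4-oxo-4H-pyran-2-yl)propyl acetate
Conditions: lipase PS (Burkholderia cepacia, immobilised), vinyl acetate, i-Pr2O, 0 °C, to about 50% conversion; chromatography
Reagents that add atoms: vinyl acetate, C=COC(C)=O
Why: Lipase-catalysed kinetic resolution by enantioselective transesterification of a primary alcohol with a β-stereocentre, as known for 2-arylpropan-1-ols, in which the acyl C–O bond formation tells the enantiomers apart so that 7 supplies C2 and 6 supplies C8.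

Step 4
Reactants: 7 (2R)-2-(6-ethyl-3,5-dimethyl-4-oxo-4H-pyran-2-yl)propyl acetate
Product: 8 2-ethyl-6-[(2R)-1-hydroxypropan-2-yl]-3,5-dimethyl-4H-pyran-4-one
Conditions: K2CO3 (cat.), MeOH, 0 °C
Reagents that add atoms: none
Why: Base-catalysed transesterification (methanolysis) of a primary acetate, under which the stereocentre is not enolisable and is untouched.

Step 5
Reactants: 8 2-ethyl-6-[(2R)-1-hydroxypropan-2-yl]-3,5-dimethyl-4H-pyran-4-one
Product: 9 (2S)-2-(6-ethyl-3,5-dimethyl-4-oxo-4H-pyran-2-yl)propanal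
Conditions: Dess–Martin periodinane, CH2Cl2, 0 °C; used at once without storage
Reagents that add atoms: none
Why: Dess–Martin oxidation is amine-free, so the primary alcohol becomes the aldehyde without a base that could enolise the now acidic α-position, and the stereocentre is kept by immediate use.

Step 6
Reactants: 6 2-ethyl-6-[(2S)-1-hydroxypropan-2-yl]-3,5-dimethyl-4H-pyran-4-one; 10 N-methoxy-N-methylpropanamide
Product: 11 2-[(2S)-1-hydroxypropan-2-yl]-3,5-dimethyl-6-[(2RS)-3-oxopentan-2-yl]-4H-pyran-4-one (epimer mixture)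
Conditions: LiN(i-Pr)2 (2.2 equiv), THF, −78 °C; 10, −78 → −40 °C; aq NH4Cl
Reagents that add atoms: none
Why: Alkoxide/lateral-carbanion dianion formation at the unhindered ethyl CH2 followed by Weinreb ketone synthesis (the chelated tetrahedral intermediate stops over-addition), with the new α-centre left unset because it is labile.

Step 7
Reactants: 11 2-[(2S)-1-hydroxypropan-2-yl]-3,5-dimethyl-6-[(2RS)-3-oxopentan-2-yl]-4H-pyran-4-one
Product: 12 2-[(2R,3S)-3-hydroxypentan-2-yl]-6-[(2S)-1-hydroxypropan-2-yl]-3,5-dimethyl-4H-pyran-4-one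
Conditions: alcohol dehydrogenase ADH-A (Rhodococcus ruber, Prelog-selective), NAD+ (cat.), i-PrOH (10 vol%), Tris–HCl buffer pH 8.5, 30 °C
Reagents that add atoms: none
Why: Proposed new method: biocatalytic dynamic kinetic reduction of an α-(4-oxopyran-2-yl) ketone, a vinylogous α-methyl β-keto ester, in which the α-hydrogen lies between the ketone and the vinylogous-ester ring so that the two epimers interconvert through the extended enol(ate) in the mildly basic buffer while the Prelog-type enzyme delivers hydride to the Re face of the better-fitting epimer only, giving the (2′R,3′S)-syn alcohol, the closest known reaction type being the enzymatic (and Noyori-type) dynamic kinetic reduction of α-alkyl β-keto esters to syn-(2R,3S)-hydroxy esters.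

Step 8
Reactants: 13 2-bromopentan-3-one; 14 triphenylphosphine
Product: 16 2-(triphenyl-λ5-phosphanylidene)pentan-3-one, via phosphonium bromide 15 (not isolated)
Conditions: toluene, 90 °C; then aq NaOH, CH2Cl2, rt
Reagents that add atoms: none
Why: SN2 alkylation of the phosphine by the α-bromo ketone and deprotonation of the salt give the ketone-stabilised ylide (standard Wittig reagent preparation).

Step 9
Reactants: 12 2-[(2R,3S)-3-hydroxypentan-2-yl]-6-[(2S)-1-hydroxypropan-2-yl]-3,5-dimethyl-4H-pyran-4-one; 16 2-(triphenyl-λ5-phosphanylidene)pentan-3-one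
Product: 18 (4E,6S)-6-{6-[(2R,3S)-3-hydroxypentan-2-yl]-3,5-dimethyl-4-oxo-4H-pyran-2-yl}-4-methylhept-4-en-3-one, via aldehyde 17 (not isolated)
Conditions: 2,2,6,6-tetramethylpiperidin-1-oxyl (10 mol%), PhI(OAc)2, CH2Cl2, rt; then 16, rt → 40 °C
Reagents that add atoms: none
Why: Nitroxyl-catalysed oxidation touches only the primary alcohol and the labile aldehyde is trapped in the same flask by an E-selective Wittig olefination with the stabilised ylide, so C8 is retained and the (E)-trisubstituted alkene is set.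

Step 10
Reactants: 18 (4E,6S)-6-{6-[(2R,3S)-3-hydroxypentan-2-yl]-3,5-dimethyl-4-oxo-4H-pyran-2-yl}-4-methylhept-4-en-3-one
Product: 19 (4E,6S)-6-{3,5-dimethyl-4-oxo-6-[(2R,3S)-3-(triethylsilyloxy)pentan-2-yl]-4H-pyran-2-yl}-4-methylhept-4-en-3-one
Conditions: Et3SiCl, imidazole, DMF, 0 °C → rt
Reagents that add atoms: chlorotriethylsilane, CC[Si](Cl)(CC)CC
Why: Standard silylation masks the C3′ hydroxyl so that only the two chain hydroxyls are acylated later, with no stereocentre affected.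

Step 11
Reactants: 19 (4E,6S)-6-{3,5-dimethyl-4-oxo-6-[(2R,3S)-3-(triethylsilyloxy)pentan-2-yl]-4H-pyran-2-yl}-4-methylhept-4-en-3-one; 9 (2S)-2-(6-ethyl-3,5-dimethyl-4-oxo-4H-pyran-2-yl)propanal
Product: 22 (2R,3S,4R,5R,6E,8S)-2-(6-ethyl-3,5-dimethyl-4-oxo-4H-pyran-2-yl)-4,6-dimethyl-8-{3,5-dimethyl-4-oxo-6-[(2R,3S)-3-(triethylsilyloxy)pentan-2-yl]-4H-pyran-2-yl}non-6-ene-3,5-diol, via enol borinate 20 (not isolated), via boron aldolate 21 (not isolated)
Conditions: Cy2BCl, Et3N, Et2O, 0 °C; 9, −78 °C; LiBH4, −78 °C; then H2O2, pH 7 buffer, MeOH, 0 °C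
Reagents that add atoms: chlorodicyclohexylborane, ClB(C1CCCCC1)C1CCCCC1 (its boron stays only in 20 and 21, none in 22)
Why: Boron-mediated aldol through a Zimmerman–Traxler chair, in which the (E)-enol borinate gives the 3,4-anti relationship and adds to the Felkin–Anh face of the α-chiral aldehyde (2,3-syn), followed by external hydride attack of LiBH4 on the six-membered boron chelate (Narasaka–Prasad-type 1,3-syn reduction) to set C5.

Step 12
Reactants: 22 (2R,3S,4R,5R,6E,8S)-2-(6-ethyl-3,5-dimethyl-4-oxo-4H-pyran-2-yl)-4,6-dimethyl-8-{3,5-dimethyl-4-oxo-6-[(2R,3S)-3-(triethylsilyloxy)pentan-2-yl]-4H-pyran-2-yl}non-6-ene-3,5-diol; 2 propanoic anhydride; 23 acetic anhydride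
Product: 25 (2R,3S,4R,5R,6E,8S)-3-acetoxy-2-(6-ethyl-3,5-dimethyl-4-oxo-4H-pyran-2-yl)-4,6-dimethyl-8-{3,5-dimethyl-4-oxo-6-[(2R,3S)-3-(triethylsilyloxy)pentan-2-yl]-4H-pyran-2-yl}non-6-en-5-yl propanoate, via monopropanoate 24 (not isolated)
Conditions: 2 (1.1 equiv), 4-(dimethylamino)pyridine (5 mol%), Et3N, CH2Cl2, −40 °C; then 23 (excess), 4-(dimethylamino)pyridine, rt
Reagents that add atoms: none
Why: Steglich-type acyl transfer in which the allylic C5 hydroxyl, flanked by an sp2 carbon, reacts before the C3 hydroxyl that sits between two methyl-bearing sp3 centres (one carrying the tetrasubstituted pyranone), so the propanoate goes to C5 and the acetate then to C3, both with retention.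

Step 13
Reactants: 25 (2R,3S,4R,5R,6E,8S)-3-acetoxy-2-(6-ethyl-3,5-dimethyl-4-oxo-4H-pyran-2-yl)-4,6-dimethyl-8-{3,5-dimethyl-4-oxo-6-[(2R,3S)-3-(triethylsilyloxy)pentan-2-yl]-4H-pyran-2-yl}non-6-en-5-yl propanoate
Product: 26 (2R,3S,4R,5R,6E,8S)-3-acetoxy-2-(6-ethyl-3,5-dimethyl-4-oxo-4H-pyran-2-yl)-8-{6-[(2R,3S)-3-hydroxypentan-2-yl]-3,5-dimethyl-4-oxo-4H-pyran-2-yl}-4,6-dimethylnon-6-en-5-yl propanoate (CNP0265513.2)
Conditions: HF·pyridine, pyridine, THF, 0 °C → rt
Reagents that add atoms: none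
Why: Buffered fluoride-mediated desilylation cleaves only the Si–O bond and leaves both esters, the alkene, both pyranones and all stereocentres untouched.

## Compound list

1 | pentan-3-one | CCC(=O)CC | starting material
2 | propanoic anhydride | CCC(=O)OC(=O)CC | starting material
3 | 2,6-diethyl-3,5-dimethyl-4H-pyran-4-one | CCc1oc(CC)c(C)c(=O)c1C | intermediate
4 | formaldehyde (monomer from paraformaldehyde) | C=O | starting material
5 | rac-2-ethyl-6-(1-hydroxypropan-2-yl)-3,5-dimethyl-4H-pyran-4-one | CCc1oc(C(C)CO)c(C)c(=O)c1C | intermediate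
6 | 2-ethyl-6-[(2S)-1-hydroxypropan-2-yl]-3,5-dimethyl-4H-pyran-4-one | OC[C@H](C)c1oc(CC)c(C)c(=O)c1C | intermediate
7 | (2R)-2-(6-ethyl-3,5-dimethyl-4-oxo-4H-pyran-2-yl)propyl acetate | CC(=O)OC[C@@H](C)c1oc(CC)c(C)c(=O)c1C | intermediate
8 | 2-ethyl-6-[(2R)-1-hydroxypropan-2-yl]-3,5-dimethyl-4H-pyran-4-one | OC[C@@H](C)c1oc(CC)c(C)c(=O)c1C | intermediate
9 | (2S)-2-(6-ethyl-3,5-dimethyl-4-oxo-4H-pyran-2-yl)propanal | O=C[C@@H](C)c1oc(CC)c(C)c(=O)c1C | intermediate
10 | N-methoxy-N-methylpropanamide | CCC(=O)N(C)OC | starting material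
11 | 2-[(2S)-1-hydroxypropan-2-yl]-3,5-dimethyl-6-[(2RS)-3-oxopentan-2-yl]-4H-pyran-4-one (epimer mixture) | OC[C@H](C)c1oc(C(C)C(=O)CC)c(C)c(=O)c1C | intermediate
12 | 2-[(2R,3S)-3-hydroxypentan-2-yl]-6-[(2S)-1-hydroxypropan-2-yl]-3,5-dimethyl-4H-pyran-4-one | OC[C@H](C)c1oc([C@H](C)[C@@H](O)CC)c(C)c(=O)c1C | intermediate
13 | 2-bromopentan-3-one (racemic) | CCC(=O)C(C)Br | starting material
14 | triphenylphosphine | c1ccc(cc1)P(c1ccccc1)c1ccccc1 | starting material
15 | (3-oxopentan-2-yl)triphenylphosphonium bromide | CCC(=O)C(C)[P+](c1ccccc1)(c1ccccc1)c1ccccc1.[Br-] | intermediate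
16 | 2-(triphenyl-λ5-phosphanylidene)pentan-3-one | CCC(=O)C(C)=P(c1ccccc1)(c1ccccc1)c1ccccc1 | intermediate
17 | (2R)-2-{6-[(2R,3S)-3-hydroxypentan-2-yl]-3,5-dimethyl-4-oxo-4H-pyran-2-yl}propanal | O=C[C@H](C)c1oc([C@H](C)[C@@H](O)CC)c(C)c(=O)c1C | intermediate
18 | (4E,6S)-6-{6-[(2R,3S)-3-hydroxypentan-2-yl]-3,5-dimethyl-4-oxo-4H-pyran-2-yl}-4-methylhept-4-en-3-one | CCC(=O)/C(C)=C/[C@H](C)c1oc([C@H](C)[C@@H](O)CC)c(C)c(=O)c1C | intermediate
19 | (4E,6S)-6-{3,5-dimethyl-4-oxo-6-[(2R,3S)-3-(triethylsilyloxy)pentan-2-yl]-4H-pyran-2-yl}-4-methylhept-4-en-3-one | CCC(=O)/C(C)=C/[C@H](C)c1oc([C@H](C)[C@@H](O[Si](CC)(CC)CC)CC)c(C)c(=O)c1C | intermediate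
20 | (2E,4E)-enol dicyclohexylborinate of 19 (O–BCy2 on C3, the C2 methyl trans to oxygen) | C/C=C(/OB(C2CCCCC2)C2CCCCC2)\C(C)=C\[C@H](C)c1oc([C@H](C)[C@@H](O[Si](CC)(CC)CC)CC)c(C)c(=O)c1C | intermediate
21 | (2R,3R,4R,6E,8S)-3-(dicyclohexylboryloxy)-2-(6-ethyl-3,5-dimethyl-4-oxo-4H-pyran-2-yl)-4,6-dimethyl-8-{3,5-dimethyl-4-oxo-6-[(2R,3S)-3-(triethylsilyloxy)pentan-2-yl]-4H-pyran-2-yl}non-6-en-5-one | O=C(/C(C)=C/[C@H](C)c1oc([C@H](C)[C@@H](O[Si](CC)(CC)CC)CC)c(C)c(=O)c1C)[C@H](C)[C@H](OB(C2CCCCC2)C2CCCCC2)[C@@H](C)c1oc(CC)c(C)c(=O)c1C | intermediate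
22 | (2R,3S,4R,5R,6E,8S)-2-(6-ethyl-3,5-dimethyl-4-oxo-4H-pyran-2-yl)-4,6-dimethyl-8-{3,5-dimethyl-4-oxo-6-[(2R,3S)-3-(triethylsilyloxy)pentan-2-yl]-4H-pyran-2-yl}non-6-ene-3,5-diol | O[C@@H](/C(C)=C/[C@H](C)c1oc([C@H](C)[C@@H](O[Si](CC)(CC)CC)CC)c(C)c(=O)c1C)[C@H](C)[C@H](O)[C@@H](C)c1oc(CC)c(C)c(=O)c1C | intermediate
23 | acetic anhydride | CC(=O)OC(C)=O | starting material
24 | (2R,3S,4R,5R,6E,8S)-2-(6-ethyl-3,5-dimethyl-4-oxo-4H-pyran-2-yl)-3-hydroxy-4,6-dimethyl-8-{3,5-dimethyl-4-oxo-6-[(2R,3S)-3-(triethylsilyloxy)pentan-2-yl]-4H-pyran-2-yl}non-6-en-5-yl propanoate | CCC(=O)O[C@@H](/C(C)=C/[C@H](C)c1oc([C@H](C)[C@@H](O[Si](CC)(CC)CC)CC)c(C)c(=O)c1C)[C@H](C)[C@H](O)[C@@H](C)c1oc(CC)c(C)c(=O)c1C | intermediate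
25 | (2R,3S,4R,5R,6E,8S)-3-acetoxy-2-(6-ethyl-3,5-dimethyl-4-oxo-4H-pyran-2-yl)-4,6-dimethyl-8-{3,5-dimethyl-4-oxo-6-[(2R,3S)-3-(triethylsilyloxy)pentan-2-yl]-4H-pyran-2-yl}non-6-en-5-yl propanoate | CCC(=O)O[C@@H](/C(C)=C/[C@H](C)c1oc([C@H](C)[C@@H](O[Si](CC)(CC)CC)CC)c(C)c(=O)c1C)[C@H](C)[C@H](OC(C)=O)[C@@H](C)c1oc(CC)c(C)c(=O)c1C | intermediate
26 | (2R,3S,4R,5R,6E,8S)-3-acetoxy-2-(6-ethyl-3,5-dimethyl-4-oxo-4H-pyran-2-yl)-8-{6-[(2R,3S)-3-hydroxypentan-2-yl]-3,5-dimethyl-4-oxo-4H-pyran-2-yl}-4,6-dimethylnon-6-en-5-yl propanoate (CNP0265513.2) | CCC(=O)O[C@@H](/C(C)=C/[C@H](C)c1oc([C@H](C)[C@@H](O)CC)c(C)c(=O)c1C)[C@H](C)[C@H](OC(C)=O)[C@@H](C)c1oc(CC)c(C)c(=O)c1C | target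

## Step count and risks

Total step count: 13.
Longest linear sequence: 10 steps (1, 2, 3, 6, 7, 9, 10, 11, 12, 13).

Three steps most likely to fail:

**Step 7 (the proposed new reduction).** The enzyme may not accept the ethyl ketone, or epimerisation at C2′ may be too slow for a dynamic process. The fallback uses known chemistry, sets out from 6 and comes back at 12. Compound 6 is silylated (t-BuMe2SiCl, imidazole) to the primary TBS ether F1. Lateral lithiation (LiN(i-Pr)2) and C-formylation with DMF give the epimeric α-pyranonyl aldehyde F2. EtTi(O-i-Pr)3 adds with Felkin–Anh selectivity to give the two syn alcohols, the wanted (2′R,3′S) alcohol F3 and its (2′S,3′R) diastereomer F4. Candida antarctica lipase B with vinyl acetate acetylates only the (R)-carbinol, turning F4 into the acetate F5, which is removed on silica. HF·pyridine then frees the primary hydroxyl of F3 to give 12. Here the relative configuration comes from substrate control and the absolute one from an enzymatic O-acylation, not from a dynamic reduction.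

**Step 11 (fragment union).** The amine may epimerise aldehyde 9, the borane may be tied up by the pyranone carbonyls, or the in-flask reduction may be unselective. The fallback sets out from 19 and comes back at 22. Kinetic enolisation and silylation (LiN(SiMe3)2, Me3SiCl, THF, −78 °C) give the (2Z)-trimethylsilyl enol ether F6. An amine-free Mukaiyama aldol with 9 under BF3·OEt2 at −78 °C gives the β-hydroxy enone F7; this goes through an open transition state with Felkin–Anh addition, the anti preference is expected to be lower, and minor isomers are removed by chromatography. A separate Narasaka–Prasad reduction (Et2BOMe, NaBH4, THF/MeOH, −78 °C) then gives 22.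

**Step 12 (differential diacylation).** The two secondary hydroxyls may not be told apart well enough, or the propanoyl group may migrate from O5 to O3 during the acetylation. The fallback sets out from 22 and comes back at 25. MnO2 in CH2Cl2 oxidises only the allylic C5 hydroxyl and returns the β-hydroxy enone F7 (the compound already met in the fallback for step 11). The lone C3 hydroxyl is acetylated (acetic anhydride, pyridine, 0 °C) to the β-acetoxy enone F8. Corey–Bakshi–Shibata reduction with tetrahydro-1-methyl-3,3-diphenyl-1H,3H-pyrrolo[1,2-c][1,3,2]oxazaborole (the enantiomer chosen for the required face) and catecholborane at −78 °C (alkenyl as the larger group) gives the (5R)-alcohol F9. Its only free hydroxyl is propanoylated (2, 4-(dimethylamino)pyridine) to give 25. The two esters are then told apart by the order in which the oxygens become available, not by their steric difference.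

## Further compounds

F1 | step 7 | 2-{(2S)-1-[tert-butyl(dimethyl)silyloxy]propan-2-yl}-6-ethyl-3,5-dimethyl-4H-pyran-4-one | CC(C)(C)[Si](C)(C)OC[C@H](C)c1oc(CC)c(C)c(=O)c1C
F2 | step 7 | (2RS)-2-(6-{(2S)-1-[tert-butyl(dimethyl)silyloxy]propan-2-yl}-3,5-dimethyl-4-oxo-4H-pyran-2-yl)propanal | CC(C)(C)[Si](C)(C)OC[C@H](C)c1oc(C(C)C=O)c(C)c(=O)c1C
F3 | step 7 | 2-{(2S)-1-[tert-butyl(dimethyl)silyloxy]propan-2-yl}-6-[(2R,3S)-3-hydroxypentan-2-yl]-3,5-dimethyl-4H-pyran-4-one | CC(C)(C)[Si](C)(C)OC[C@H](C)c1oc([C@H](C)[C@@H](O)CC)c(C)c(=O)c1C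
F4 | step 7 | 2-{(2S)-1-[tert-butyl(dimethyl)silyloxy]propan-2-yl}-6-[(2S,3R)-3-hydroxypentan-2-yl]-3,5-dimethyl-4H-pyran-4-one | CC(C)(C)[Si](C)(C)OC[C@H](C)c1oc([C@@H](C)[C@H](O)CC)c(C)c(=O)c1C
F5 | step 7 | (2S,3R)-2-(6-{(2S)-1-[tert-butyl(dimethyl)silyloxy]propan-2-yl}-3,5-dimethyl-4-oxo-4H-pyran-2-yl)pentan-3-yl acetate | CC(C)(C)[Si](C)(C)OC[C@H](C)c1oc([C@@H](C)[C@H](OC(C)=O)CC)c(C)c(=O)c1C
F6 | step 11 | (2Z,4E)-trimethylsilyl enol ether of 19 (Me3SiO on C3, the C2 methyl cis to oxygen) | C/C=C(\O[Si](C)(C)C)/C(C)=C/[C@H](C)c1oc([C@H](C)[C@@H](O[Si](CC)(CC)CC)CC)c(C)c(=O)c1C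
F7 | step 11 | (2R,3R,4R,6E,8S)-2-(6-ethyl-3,5-dimethyl-4-oxo-4H-pyran-2-yl)-3-hydroxy-4,6-dimethyl-8-{3,5-dimethyl-4-oxo-6-[(2R,3S)-3-(triethylsilyloxy)pentan-2-yl]-4H-pyran-2-yl}non-6-en-5-one | O=C(/C(C)=C/[C@H](C)c1oc([C@H](C)[C@@H](O[Si](CC)(CC)CC)CC)c(C)c(=O)c1C)[C@H](C)[C@H](O)[C@@H](C)c1oc(CC)c(C)c(=O)c1C
F8 | step 12 | (2R,3R,4R,6E,8S)-2-(6-ethyl-3,5-dimethyl-4-oxo-4H-pyran-2-yl)-4,6-dimethyl-5-oxo-8-{3,5-dimethyl-4-oxo-6-[(2R,3S)-3-(triethylsilyloxy)pentan-2-yl]-4H-pyran-2-yl}non-6-en-3-yl acetate | O=C(/C(C)=C/[C@H](C)c1oc([C@H](C)[C@@H](O[Si](CC)(CC)CC)CC)c(C)c(=O)c1C)[C@H](C)[C@H](OC(C)=O)[C@@H](C)c1oc(CC)c(C)c(=O)c1C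
F9 | step 12 | (2R,3S,4S,5R,6E,8S)-2-(6-ethyl-3,5-dimethyl-4-oxo-4H-pyran-2-yl)-5-hydroxy-4,6-dimethyl-8-{3,5-dimethyl-4-oxo-6-[(2R,3S)-3-(triethylsilyloxy)pentan-2-yl]-4H-pyran-2-yl}non-6-en-3-yl acetate | O[C@@H](/C(C)=C/[C@H](C)c1oc([C@H](C)[C@@H](O[Si](CC)(CC)CC)CC)c(C)c(=O)c1C)[C@H](C)[C@H](OC(C)=O)[C@@H](C)c1oc(CC)c(C)c(=O)c1C
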